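**Strategy.** The pyran ring of the lower unit (O1, C2, C3, C4, C4a, C8a) is made by one-carbon expansion of a cis-2-aryl-2,3-dihydrobenzofuran, which an enantioselective rhodium-carbenoid C–H insertion provides. The key step exploits the electron-rich ring A carbon C4a (ortho to the C5 and C8a oxygens, para to the C7 oxygen): it migrates from C3 to the exocyclic CH2 (the future C4) through a phenonium ion while acetate enters at C3 with inversion, so the cis five-membered ring is relayed into the 2,3-cis flavan. The upper unit comes from (−)-catechin; C4–C8 coupling, inversion of its C3 carbinol by oxidation and reduction, hydroxylation of the lower C4 and hydrogenolysis complete the synthesis.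

Key step: step 7

Remark: Rh2(PTTL)4, dirhodium tetrakis[N-phthaloyl-tert-leucinate], is taken as whichever enantiomer delivers the (2S,3R) cis ester 7.

Step 1
Reactants: 1 2',4',6'-trihydroxyacetophenone
Product: 2 1-{2-hydroxy-4,6-bis[4-(trifluoromethyl)benzyloxy]phenyl}ethanone
Conditions: 4-(trifluoromethyl)benzyl bromide (2.1 equiv), K2CO3, DMF, rt
Reagents that add atoms: 4-(trifluoromethyl)benzyl bromide FC(F)(F)c1ccc(CBr)cc1
Why: Williamson etherification in which the para and one ortho hydroxyl react while the second ortho hydroxyl stays hydrogen-bonded to the carbonyl; the electron-poor benzyl groups are chosen because their benzylic C–H bonds are deactivated toward the carbenoid of step 5 and inert to DDQ.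

Step 2
Reactants: 2 1-{2-hydroxy-4,6-bis[4-(trifluoromethyl)benzyloxy]phenyl}ethanone; 3 3,4-bis(benzyloxy)benzyl chloride
Product: 4 1-{2-[3,4-bis(benzyloxy)benzyloxy]-4,6-bis[4-(trifluoromethyl)benzyloxy]phenyl}ethanone
Conditions: K2CO3, Bu4NI (cat.), DMF, 60 °C
Reagents that add atoms: none
Why: Williamson etherification of the chelated phenol under forcing conditions, installing the benzyl group that becomes C2 and ring B of the lower unit.

Step 3
Reactants: 4 1-{2-[3,4-bis(benzyloxy)benzyloxy]-4,6-bis[4-(trifluoromethyl)benzyloxy]phenyl}ethanone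
Product: 5 methyl 2-{2-[3,4-bis(benzyloxy)benzyloxy]-4,6-bis[4-(trifluoromethyl)benzyloxy]phenyl}acetate
Conditions: Tl(NO3)3·3H2O, MeOH/HC(OMe)3, rt
Reagents that add atoms: methanol CO
Why: Thallium trinitrate oxidative rearrangement of an aryl methyl ketone, in which oxythallation of the enol ether is followed by 1,2-shift of the very electron-rich aryl group to give the methyl arylacetate.

Step 4
Reactants: 5 methyl 2-{2-[3,4-bis(benzyloxy)benzyloxy]-4,6-bis[4-(trifluoromethyl)benzyloxy]phenyl}acetate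
Product: 6 methyl 2-diazo-2-{2-[3,4-bis(benzyloxy)benzyloxy]-4,6-bis[4-(trifluoromethyl)benzyloxy]phenyl}acetate
Conditions: 4-acetamidobenzenesulfonyl azide, DBU, MeCN, 0 °C to rt
Reagents that add atoms: 4-acetamidobenzenesulfonyl azide CC(=O)Nc1ccc(cc1)S(=O)(=O)N=[N+]=[N-]
Why: Regitz diazo transfer to the benzylic ester methylene, the standard entry to aryl diazoacetates.

Step 5
Reactants: 6 methyl 2-diazo-2-{2-[3,4-bis(benzyloxy)benzyloxy]-4,6-bis[4-(trifluoromethyl)benzyloxy]phenyl}acetate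
Product: 7 methyl (2S,3R)-2-[3,4-bis(benzyloxy)phenyl]-4,6-bis[4-(trifluoromethyl)benzyloxy]-2,3-dihydrobenzofuran-3-carboxylate (2,3-cis)
Conditions: Rh2(PTTL)4 (1 mol %, the enantiomer that leads to 7), toluene, −60 °C
Reagents that add atoms: none
Why: Intramolecular 1,5 C–H insertion of the donor/acceptor dirhodium carbenoid into the electron-rich benzylic C–H of the ortho 3,4-bis(benzyloxy)benzyl ether, a concerted insertion that gives the cis ester kinetically and sets C2 and C3 under control of the chiral carboxylate ligands, while the deactivated trifluoromethylbenzyl C–H bonds on the other ortho oxygen do not compete.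

Step 6
Reactants: 7 methyl (2S,3R)-2-[3,4-bis(benzyloxy)phenyl]-4,6-bis[4-(trifluoromethyl)benzyloxy]-2,3-dihydrobenzofuran-3-carboxylate
Product: 8 {(2S,3S)-2-[3,4-bis(benzyloxy)phenyl]-4,6-bis[4-(trifluoromethyl)benzyloxy]-2,3-dihydrobenzofuran-3-yl}methanol (2,3-cis)
Conditions: i-Bu2AlH (3 equiv), CH2Cl2, −78 °C
Reagents that add atoms: none
Why: Reduction of the ester to the primary alcohol with a non-basic aluminium hydride, so that the epimerisable C3 centre keeps its cis configuration.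

Step 7
Reactants: 8 {(2S,3S)-2-[3,4-bis(benzyloxy)phenyl]-4,6-bis[4-(trifluoromethyl)benzyloxy]-2,3-dihydrobenzofuran-3-yl}methanol
Product: 11 (2R,3R)-2-[3,4-bis(benzyloxy)phenyl]-5,7-bis[4-(trifluoromethyl)benzyloxy]chroman-3-yl acetate (2,3-cis), via primary mesylate 9 (not isolated), via spiro phenonium ion 10 (not isolated)
Conditions: Ms2O, Et3N, CH2Cl2, −20 °C; then NaOAc, AcOH, 40 °C
Reagents that add atoms: sodium acetate CC(=O)[O-].[Na+]
Why: Ionisation of the primary mesylate 9 is assisted by the 2,4,6-trioxygenated ring A, whose ipso carbon (the future C4a) closes onto the CH2 carbon in 3-exo-tet mode to give the bridged phenonium ion 10. Acetate then attacks the secondary carbon C3 anti to the departing aryl carbon, so the bond shared by the three- and five-membered rings breaks and the six-membered ring O1–C2–C3–C4–C4a–C8a arises by this bond fission and not by a cyclisation. The closest known reaction type is the solvolytic neophyl (phenonium) Wagner–Meerwein 1,2-aryl shift, as in the ring expansion of 1-indanylmethyl sulfonates to 2-tetralyl esters. C2 is untouched and C3 is inverted as C4a is replaced by oxygen, which translates the cis dihydrobenzofuran into the 2,3-cis flavan with the acetate cis to the C2 aryl group. The step needs opening at C3 and not at CH2 (which would only return the unrearranged primary acetate); this should be secured by the greater cationic character of the secondary carbon and by relief of the bicyclo[3.1.0] strain. It also needs capture before a free C3 cation can rearrange, which the buffered acetate medium, the chloride-free activation with Ms2O and the lack of any C2 substituent antiperiplanar to the breaking bond should ensure.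

Step 8
Reactants: 12 (−)-catechin, (2S,3R)-2-(3,4-dihydroxyphenyl)chroman-3,5,7-triol
Product: 13 (2S,3R)-5,7,3',4'-tetra-O-benzylcatechin
Conditions: BnBr (4.4 equiv), K2CO3, DMF, 0 °C to rt
Reagents that add atoms: benzyl bromide BrCc1ccccc1
Why: Williamson etherification selective for the four phenols, the aliphatic C3 hydroxyl not being deprotonated by carbonate.

Step 9
Reactants: 13 (2S,3R)-5,7,3',4'-tetra-O-benzylcatechin
Product: 14 (2S,3R,4R)-5,7,3',4'-tetra-O-benzyl-4-(2-ethoxyethoxy)flavan-3-ol (2,4-trans ether)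
Conditions: DDQ (2 equiv), 2-ethoxyethanol, CH2Cl2, rt
Reagents that add atoms: 2-ethoxyethanol CCOCCO
Why: DDQ abstracts hydride from C4, the methylene conjugated to the 5,7-dialkoxy ring, and the alcohol traps the cation anti to the C2 aryl group, as known for benzylated catechin; the C4 configuration is lost again in step 10.

Step 10
Reactants: 14 (2S,3R,4R)-5,7,3',4'-tetra-O-benzyl-4-(2-ethoxyethoxy)flavan-3-ol; 11 (2R,3R)-2-[3,4-bis(benzyloxy)phenyl]-5,7-bis[4-(trifluoromethyl)benzyloxy]chroman-3-yl acetate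
Product: 15 protected ent-catechin-(4β→8)-epicatechin lower-unit 3-acetate [upper (2S,3R,4R) tetra-O-benzylflavan-3-ol bonded from C4 to C8 of unit 11; upper ring C 2,3-trans-3,4-trans]
Conditions: Me3SiOTf (0.2 equiv), 11 (2 equiv), CH2Cl2, −78 °C
Reagents that add atoms: none
Why: Lewis-acid ionisation of the C4 ether gives the flavan-4-yl cation, which undergoes Friedel–Crafts attack by C8 of 11 (ortho and para to three ring oxygens) anti to the C3 oxygen, giving the 3,4-trans, 2,4-cis linkage as in procyanidin B3-type couplings, while 11 has no C4 leaving group and cannot act as an electrophile.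

Step 11
Reactants: 15 protected ent-catechin-(4β→8)-epicatechin lower-unit 3-acetate
Product: 16 upper-unit C3 ketone of 15, (2S,4R) with 2,4-cis aryl groups
Conditions: Dess–Martin periodinane, pyridine, CH2Cl2, rt
Reagents that add atoms: none
Why: Dess–Martin oxidation of the only free hydroxyl, the lower C3 oxygen being masked as acetate; C4 is now α to the carbonyl, so any 4-epimer carried from step 10 can equilibrate to the 2,4-cis diequatorial ketone.

Step 12
Reactants: 16 upper-unit C3 ketone of 15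
Product: 17 ketone 16 carrying a 4β-hydroxyl on the lower unit, lower ring C (2R,3R,4S), 2,3-cis-3,4-trans
Conditions: DDQ (1.5 equiv), CH2Cl2/H2O 20:1, 0 °C to rt
Reagents that add atoms: water O
Why: DDQ benzylic oxidation at the lower C4 methylene, the only C–H position conjugated to a trioxygenated ring that is not deactivated (the upper C4–H is α to the carbonyl), with water adding to the cation trans to the C3 acetate and the C2 aryl group as in the C4 functionalisation of epicatechin ethers.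

Step 13
Reactants: 17 ketone 16 carrying a 4β-hydroxyl on the lower unit
Product: 19 benzyl-protected triol [upper unit (2S,3S,4R) all-cis flavan-3-ol; lower unit (2R,3R,4S) flavan-3,4-diol], via all-cis alcohol acetate 18 (not isolated)
Conditions: LiBH(s-Bu)3, THF, −78 °C; then K2CO3, MeOH, rt
Reagents that add atoms: none
Why: The bulky hydride attacks the C3 ketone from the face opposite the two cis aryl substituents at C2 and C4 (equatorial attack), giving the axial all-cis alcohol as in the catechin-to-epicatechin inversion, and methanolysis then removes the acetate.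

Step 14
Reactants: 19 benzyl-protected triol
Product: 20 (2R,3R,4S)-2-(3,4-dihydroxyphenyl)-8-[(2S,3S,4R)-2-(3,4-dihydroxyphenyl)-3,5,7-trihydroxychroman-4-yl]chroman-3,4,5,7-tetrol
Conditions: H2 (1 atm), Pd(OH)2/C, THF/EtOAc/H2O, rt
Reagents that add atoms: none
Why: Hydrogenolysis of the six benzyl and two 4-(trifluoromethyl)benzyl aryl ethers under neutral, alcohol-free conditions, which should spare the secondary benzylic C4 hydroxyl and avoid acid-induced ionisation of the flavan-3,4-diol.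

**Compound list**

1 | 2',4',6'-trihydroxyacetophenone | CC(=O)c1c(O)cc(O)cc1O | starting material
2 | 1-{2-hydroxy-4,6-bis[4-(trifluoromethyl)benzyloxy]phenyl}ethanone | CC(=O)c1c(O)cc(OCc2ccc(cc2)C(F)(F)F)cc1OCc1ccc(cc1)C(F)(F)F | intermediate
3 | 3,4-bis(benzyloxy)benzyl chloride | ClCc1ccc(OCc2ccccc2)c(OCc2ccccc2)c1 | starting material
4 | 1-{2-[3,4-bis(benzyloxy)benzyloxy]-4,6-bis[4-(trifluoromethyl)benzyloxy]phenyl}ethanone | CC(=O)c1c(OCc2ccc(OCc3ccccc3)c(OCc3ccccc3)c2)cc(OCc2ccc(cc2)C(F)(F)F)cc1OCc1ccc(cc1)C(F)(F)F | intermediate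
5 | methyl 2-{2-[3,4-bis(benzyloxy)benzyloxy]-4,6-bis[4-(trifluoromethyl)benzyloxy]phenyl}acetate | COC(=O)Cc1c(OCc2ccc(OCc3ccccc3)c(OCc3ccccc3)c2)cc(OCc2ccc(cc2)C(F)(F)F)cc1OCc1ccc(cc1)C(F)(F)F | intermediate
6 | methyl 2-diazo-2-{2-[3,4-bis(benzyloxy)benzyloxy]-4,6-bis[4-(trifluoromethyl)benzyloxy]phenyl}acetate | COC(=O)C(=[N+]=[N-])c1c(OCc2ccc(OCc3ccccc3)c(OCc3ccccc3)c2)cc(OCc2ccc(cc2)C(F)(F)F)cc1OCc1ccc(cc1)C(F)(F)F | intermediate
7 | methyl (2S,3R)-2-[3,4-bis(benzyloxy)phenyl]-4,6-bis[4-(trifluoromethyl)benzyloxy]-2,3-dihydrobenzofuran-3-carboxylate (cis) | COC(=O)[C@H]1[C@@H](c2ccc(OCc3ccccc3)c(OCc3ccccc3)c2)Oc2cc(OCc3ccc(cc3)C(F)(F)F)cc(OCc3ccc(cc3)C(F)(F)F)c12 | intermediate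
8 | {(2S,3S)-2-[3,4-bis(benzyloxy)phenyl]-4,6-bis[4-(trifluoromethyl)benzyloxy]-2,3-dihydrobenzofuran-3-yl}methanol (cis) | OC[C@H]1[C@@H](c2ccc(OCc3ccccc3)c(OCc3ccccc3)c2)Oc2cc(OCc3ccc(cc3)C(F)(F)F)cc(OCc3ccc(cc3)C(F)(F)F)c12 | intermediate
9 | methanesulfonate of alcohol 8 | CS(=O)(=O)OC[C@H]1[C@@H](c2ccc(OCc3ccccc3)c(OCc3ccccc3)c2)Oc2cc(OCc3ccc(cc3)C(F)(F)F)cc(OCc3ccc(cc3)C(F)(F)F)c12 | intermediate
10 | spiro phenonium ion: cyclopropane fused across C3 and the ring A ipso carbon, CH2 on the face of the former CH2OMs group, charge delocalised into ring A (oxocarbenium form drawn) | c1ccccc1COc1ccc(cc1OCc1ccccc1)[C@H]1OC2=CC(=[O+]Cc3ccc(cc3)C(F)(F)F)C=C(OCc3ccc(cc3)C(F)(F)F)[C@@]23C[C@@H]13 | intermediate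
11 | (2R,3R)-2-[3,4-bis(benzyloxy)phenyl]-5,7-bis[4-(trifluoromethyl)benzyloxy]chroman-3-yl acetate (2,3-cis) | CC(=O)O[C@@H]1Cc2c(OCc3ccc(cc3)C(F)(F)F)cc(OCc3ccc(cc3)C(F)(F)F)cc2O[C@@H]1c1ccc(OCc2ccccc2)c(OCc2ccccc2)c1 | intermediate
12 | (−)-catechin, (2S,3R) | O[C@@H]1Cc2c(O)cc(O)cc2O[C@H]1c1ccc(O)c(O)c1 | starting material
13 | (2S,3R)-5,7,3',4'-tetra-O-benzylcatechin | O[C@@H]1Cc2c(OCc3ccccc3)cc(OCc3ccccc3)cc2O[C@H]1c1ccc(OCc2ccccc2)c(OCc2ccccc2)c1 | intermediate
14 | (2S,3R,4R)-5,7,3',4'-tetra-O-benzyl-4-(2-ethoxyethoxy)flavan-3-ol | O[C@@H]1[C@H](OCCOCC)c2c(OCc3ccccc3)cc(OCc3ccccc3)cc2O[C@H]1c1ccc(OCc2ccccc2)c(OCc2ccccc2)c1 | intermediate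
15 | protected dimer, upper (2S,3R,4R) 3-ol, C4→C8 bond, lower (2R,3R) 3-acetate | O[C@@H]1[C@@H](c2c(OCc3ccc(cc3)C(F)(F)F)cc(OCc3ccc(cc3)C(F)(F)F)c3C[C@@H](OC(C)=O)[C@@H](c4ccc(OCc5ccccc5)c(OCc5ccccc5)c4)Oc23)c2c(OCc3ccccc3)cc(OCc3ccccc3)cc2O[C@H]1c1ccc(OCc2ccccc2)c(OCc2ccccc2)c1 | intermediate
16 | upper C3 ketone of 15, (2S,4R) | O=C1[C@@H](c2c(OCc3ccc(cc3)C(F)(F)F)cc(OCc3ccc(cc3)C(F)(F)F)c3C[C@@H](OC(C)=O)[C@@H](c4ccc(OCc5ccccc5)c(OCc5ccccc5)c4)Oc23)c2c(OCc3ccccc3)cc(OCc3ccccc3)cc2O[C@H]1c1ccc(OCc2ccccc2)c(OCc2ccccc2)c1 | intermediate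
17 | ketone 16 with lower 4β-hydroxyl, lower (2R,3R,4S) | O=C1[C@@H](c2c(OCc3ccc(cc3)C(F)(F)F)cc(OCc3ccc(cc3)C(F)(F)F)c3[C@H](O)[C@@H](OC(C)=O)[C@@H](c4ccc(OCc5ccccc5)c(OCc5ccccc5)c4)Oc23)c2c(OCc3ccccc3)cc(OCc3ccccc3)cc2O[C@H]1c1ccc(OCc2ccccc2)c(OCc2ccccc2)c1 | intermediate
18 | upper (2S,3S,4R) all-cis alcohol, lower 3-acetate 4β-ol | O[C@H]1[C@@H](c2c(OCc3ccc(cc3)C(F)(F)F)cc(OCc3ccc(cc3)C(F)(F)F)c3[C@H](O)[C@@H](OC(C)=O)[C@@H](c4ccc(OCc5ccccc5)c(OCc5ccccc5)c4)Oc23)c2c(OCc3ccccc3)cc(OCc3ccccc3)cc2O[C@H]1c1ccc(OCc2ccccc2)c(OCc2ccccc2)c1 | intermediate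
19 | benzyl-protected triol, upper (2S,3S,4R), lower (2R,3R,4S) | O[C@H]1[C@@H](c2c(OCc3ccc(cc3)C(F)(F)F)cc(OCc3ccc(cc3)C(F)(F)F)c3[C@H](O)[C@@H](O)[C@@H](c4ccc(OCc5ccccc5)c(OCc5ccccc5)c4)Oc23)c2c(OCc3ccccc3)cc(OCc3ccccc3)cc2O[C@H]1c1ccc(OCc2ccccc2)c(OCc2ccccc2)c1 | intermediate
20 | (2R,3R,4S)-2-(3,4-dihydroxyphenyl)-8-[(2S,3S,4R)-2-(3,4-dihydroxyphenyl)-3,5,7-trihydroxychroman-4-yl]chroman-3,4,5,7-tetrol | Oc1cc(O)c2c(c1)O[C@@H](c1ccc(O)c(O)c1)[C@@H](O)[C@H]2c1c(O)cc(O)c2c1O[C@H](c1ccc(O)c(O)c1)[C@H](O)[C@H]2O | target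

**Summary**

Total step count: 14. Longest linear sequence: 12 steps (steps 1 to 7, then 10 to 14).

Steps most likely to fail:

1. Step 7. The bridged ion may open at the primary carbon and return to the five-membered ring, or a free C3 cation may escape into oxygen-shift or hydride-shift pathways. Fallback, from compound 7 back to compound 11: a semipinacol version in which a C3 hydroxyl makes opening at C3 end in a carbonyl. The potassium enolate of 7 (KN(SiMe3)2, THF, −78 °C) is hydroxylated with 2-(phenylsulfonyl)-3-phenyloxaziridine to the tertiary hydroxy ester F1 (hydroxyl expected trans to the C2 aryl group; this centre is erased later). LiAlH4 gives the diol F2, and TsCl in pyridine sulfonylates the primary hydroxyl to the monotosylate F3. Heating with LiClO4 and CaCO3 in THF causes the same aryl shift, now ending in the flavan-3-one F4. LiBH(s-Bu)3 at −78 °C gives the 2,3-cis flavan-3-ol F5, and Ac2O in pyridine returns 11.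

2. Step 12. Oxidation of the enol of the upper ketone, or over-oxidation of the new benzylic carbinol, may compete with hydroxylation of the lower C4. Fallback, from compounds 11 and 14 back to compound 18: the C4 oxygen is prepared before the coupling and carried as a thioether. DDQ and 2-ethoxyethanol convert 11 into the 4β-(2-ethoxyethoxy) acetate F6. 2,6-Dimethylbenzenethiol with BF3·OEt2 at −78 °C exchanges the ether for the 4β-arylthio group to give thioether F7. BF3·OEt2-promoted coupling with 14, to which the thioether is inert, gives the dimer F8. Dess–Martin oxidation gives the ketone F9 and LiBH(s-Bu)3 gives the all-cis alcohol F10. AgOTf in wet THF with 2,6-di-tert-butylpyridine then hydrolyses the thioether with delivery of water trans to the C3 acetate and gives 18, which is deacetylated with K2CO3 in MeOH to 19.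

3. Step 5. Enantioselectivity and cis selectivity may erode in the insertion of the doubly ortho-substituted carbenoid. Fallback, from compound 6 back to compound 8: resolution in place of catalyst control. Rh2(OAc)4 gives the racemic cis ester, that is 7 together with its enantiomer F11. i-Bu2AlH gives the racemic alcohol, 8 together with its enantiomer F12. Esterification with (R)-2-methoxy-2-phenylacetic acid (DCC, DMAP) gives the diastereomeric esters F13 (from 8) and F14 (from F12), which are separated by chromatography or crystallisation. K2CO3 in MeOH cleaves F13 and returns 8.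

**Further compounds**

F1 | step 7 | methyl (2R,3S)-2-[3,4-bis(benzyloxy)phenyl]-3-hydroxy-4,6-bis[4-(trifluoromethyl)benzyloxy]-2,3-dihydrobenzofuran-3-carboxylate (hydroxyl trans to aryl) | COC(=O)[C@@]1(O)[C@@H](c2ccc(OCc3ccccc3)c(OCc3ccccc3)c2)Oc2cc(OCc3ccc(cc3)C(F)(F)F)cc(OCc3ccc(cc3)C(F)(F)F)c12
F2 | step 7 | corresponding 3-hydroxy-3-(hydroxymethyl) diol | OC[C@@]1(O)[C@@H](c2ccc(OCc3ccccc3)c(OCc3ccccc3)c2)Oc2cc(OCc3ccc(cc3)C(F)(F)F)cc(OCc3ccc(cc3)C(F)(F)F)c12
F3 | step 7 | primary p-toluenesulfonate of diol F2 | Cc1ccc(cc1)S(=O)(=O)OC[C@@]1(O)[C@@H](c2ccc(OCc3ccccc3)c(OCc3ccccc3)c2)Oc2cc(OCc3ccc(cc3)C(F)(F)F)cc(OCc3ccc(cc3)C(F)(F)F)c12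
F4 | step 7 | (2R)-2-[3,4-bis(benzyloxy)phenyl]-5,7-bis[4-(trifluoromethyl)benzyloxy]chroman-3-one | O=C1Cc2c(OCc3ccc(cc3)C(F)(F)F)cc(OCc3ccc(cc3)C(F)(F)F)cc2O[C@@H]1c1ccc(OCc2ccccc2)c(OCc2ccccc2)c1
F5 | step 7 | (2R,3R)-2-[3,4-bis(benzyloxy)phenyl]-5,7-bis[4-(trifluoromethyl)benzyloxy]chroman-3-ol (2,3-cis) | O[C@@H]1Cc2c(OCc3ccc(cc3)C(F)(F)F)cc(OCc3ccc(cc3)C(F)(F)F)cc2O[C@@H]1c1ccc(OCc2ccccc2)c(OCc2ccccc2)c1
F6 | step 12 | 4β-(2-ethoxyethoxy) derivative of acetate 11 (3,4-trans) | CC(=O)O[C@@H]1[C@@H](OCCOCC)c2c(OCc3ccc(cc3)C(F)(F)F)cc(OCc3ccc(cc3)C(F)(F)F)cc2O[C@@H]1c1ccc(OCc2ccccc2)c(OCc2ccccc2)c1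
F7 | step 12 | 4β-(2,6-dimethylphenylthio) derivative of acetate 11 (3,4-trans) | CC(=O)O[C@@H]1[C@@H](Sc2c(C)cccc2C)c2c(OCc3ccc(cc3)C(F)(F)F)cc(OCc3ccc(cc3)C(F)(F)F)cc2O[C@@H]1c1ccc(OCc2ccccc2)c(OCc2ccccc2)c1
F8 | step 12 | dimer 15 carrying the lower 4β-(2,6-dimethylphenylthio) group | O[C@@H]1[C@@H](c2c(OCc3ccc(cc3)C(F)(F)F)cc(OCc3ccc(cc3)C(F)(F)F)c3[C@H](Sc4c(C)cccc4C)[C@@H](OC(C)=O)[C@@H](c4ccc(OCc5ccccc5)c(OCc5ccccc5)c4)Oc23)c2c(OCc3ccccc3)cc(OCc3ccccc3)cc2O[C@H]1c1ccc(OCc2ccccc2)c(OCc2ccccc2)c1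
F9 | step 12 | upper C3 ketone of F8 | O=C1[C@@H](c2c(OCc3ccc(cc3)C(F)(F)F)cc(OCc3ccc(cc3)C(F)(F)F)c3[C@H](Sc4c(C)cccc4C)[C@@H](OC(C)=O)[C@@H](c4ccc(OCc5ccccc5)c(OCc5ccccc5)c4)Oc23)c2c(OCc3ccccc3)cc(OCc3ccccc3)cc2O[C@H]1c1ccc(OCc2ccccc2)c(OCc2ccccc2)c1
F10 | step 12 | upper all-cis (2S,3S,4R) alcohol from F9, lower 3-acetate 4β-thioether | O[C@H]1[C@@H](c2c(OCc3ccc(cc3)C(F)(F)F)cc(OCc3ccc(cc3)C(F)(F)F)c3[C@H](Sc4c(C)cccc4C)[C@@H](OC(C)=O)[C@@H](c4ccc(OCc5ccccc5)c(OCc5ccccc5)c4)Oc23)c2c(OCc3ccccc3)cc(OCc3ccccc3)cc2O[C@H]1c1ccc(OCc2ccccc2)c(OCc2ccccc2)c1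
F11 | step 5 | (2R,3S) enantiomer of ester 7 | COC(=O)[C@@H]1[C@H](c2ccc(OCc3ccccc3)c(OCc3ccccc3)c2)Oc2cc(OCc3ccc(cc3)C(F)(F)F)cc(OCc3ccc(cc3)C(F)(F)F)c12
F12 | step 5 | (2R,3R) enantiomer of alcohol 8 | OC[C@@H]1[C@H](c2ccc(OCc3ccccc3)c(OCc3ccccc3)c2)Oc2cc(OCc3ccc(cc3)C(F)(F)F)cc(OCc3ccc(cc3)C(F)(F)F)c12
F13 | step 5 | (R)-2-methoxy-2-phenylacetate of alcohol 8 | CO[C@H](c1ccccc1)C(=O)OC[C@H]1[C@@H](c2ccc(OCc3ccccc3)c(OCc3ccccc3)c2)Oc2cc(OCc3ccc(cc3)C(F)(F)F)cc(OCc3ccc(cc3)C(F)(F)F)c12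
F14 | step 5 | (R)-2-methoxy-2-phenylacetate of alcohol F12 | CO[C@H](c1ccccc1)C(=O)OC[C@@H]1[C@H](c2ccc(OCc3ccccc3)c(OCc3ccccc3)c2)Oc2cc(OCc3ccc(cc3)C(F)(F)F)cc(OCc3ccc(cc3)C(F)(F)F)c12
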